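The earlier runs and the new flask were computed with constants of no real substance, noise included.

If the substrate is counted by its logarithm, L = −ln(fraction of substrate left), the slope s of L against time follows the reagent still available, so the alder rows below read as a reagent gauge.

| setting | alder | flask |
|---|---|---|
| substrate | 0.50 M | 0.50 M |
| reagent in the second phase | 0.68 M | 0.450 M |
| remark | run made earlier |  |
| time |  | 25 min |
| volume of the second phase over the first |  | 0.50 |

alder run (percent of the substrate charged)

| time / min | target / % | idle adduct / % |
|---|---|---|
| 0.417 | 15.5 | 6.0 |
| 0.833 | 23.2 | 6.0 |
| 1.33 | 29.8 | 5.2 |
| 1.50 | 32.4 | 4.8 |
| 2.00 | 34.7 | 5.8 |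
| 2.50 | 37.6 | 5.6 |

(each reading ± 1 percentage point)

- for target the idle adduct is counted in
- in the second phase: reagent in the second phase; everything else is in the first
- charges count per volume of the first phase; a concentration in a rate is the amount of a species over the volume of its own phase; every rate counts per litre of the first phase
- the analysis behind the earlier runs scatters by 1 percentage point, standard deviation
- what may be going on: reagent in the reaction phase <-> reagent in the second phase; substrate + reagent in the reaction phase -> target; reagent in the reaction phase + target <-> idle adduct; 2 reagent in the reaction phase -> self-condensation product
- the earlier runs hold the two phases in the same ratio of volumes as the flask asked about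

- the target and idle adduct together standing at 25 min, as a percentage of the substrate charged
- part of the substrate charged that has reacted at 25 min

Reading the target column, which counts the idle adduct too, I found L at 0.168 in the first row, 0.264 in the second and 0.472 in the last. So s fell from 0.404 min⁻¹ over the first row to 0.125 min⁻¹ between the second and the last, a drop of 0.985 min⁻¹ per unit of L. Running that line back to the start and dividing by the alder reagent charge, I read a constant k of 0.0119 M⁻¹ s⁻¹. Each unit of L costs c(substrate) of reagent for target and ρ·c(reagent) for self-condensation, so the drop equals k·c(substrate) + ρs, and over the mean of those stretches this gave the loss ratio ρ, reagent lost to self-condensation against reagent taken into target at equal concentrations, of 2.65, a reading with the scatter of the rows. Integrated, the fraction of substrate left when the reagent is spent is (1 + (ρ − 1)·c(reagent)/c(substrate))^(−1/(ρ − 1)). For the flask, charged with less reagent than substrate, so that the reagent is the limiting reagent, this meant 42.4% reacted, and I committed to that ceiling for y and cv alike, since the flask is read ten times later than the last alder row.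

The forecast, reckoned apart from mine, said 42% and 42%, holding that “the reagent is being lost far faster than stoichiometry requires”.

The flask gave 45.4% and 45.4%.

    reagent in the reaction phase ⇌ reagent in the second phase, rate k1*([reagent in the reaction phase] - [reagent in the second phase]/K1) per volume of the first phase (partition coefficient = 0.350, kL = 0.320 s⁻¹)
    substrate + reagent in the reaction phase → target (k = 0.0170 M⁻¹ s⁻¹)
    reagent in the reaction phase + target ⇌ idle adduct, settled at all times (K = 2.10 M⁻¹)
    2 reagent in the reaction phase → self-condensation product (k = 0.0250 M⁻¹ s⁻¹)

In the flask, uptake from the second phase had half its turnover done by 0.413 s and self-condensation by 0.449 min, earlier than the path to target at 1.23 min. By 12.5 min c(reagent in the reaction phase) stood at 0.00550 M with target at 43.9%, and the 45.4% lay 3 percentage points above my ceiling. On a neighbour charged with 0.12 M of substrate, the time and all else held, ρ gave 69.8% reacted when the reagent is spent; the computed neighbour stood at 66.0% at 25.0 min, with 0.00933 M of reagent in the reaction phase still there.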